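The dihydronaphthalene ring (C1 bears the pyrone, C2 the methyl ester) is cut at C4–C4a and C1–C2, a [3+3] union of an aryl(pyronyl)methyl unit with an itaconate. The key step exploits that C1 is flanked by pyrone C3′, whose enoate C3′=C4′–C2′=O makes a C1 carbonate a Morita–Baylis–Hillman carbonate, and by catechol-ring carbon C8a, whose neighbour C4a can carry bromine. In one pot, a Heck coupling forms C4–C4a and a chiral Lewis base then closes C1–C2 by allylic alkylation, setting both stereocentres. The precursor is a (2-bromoaryl)(pyron-3-yl)methyl tert-butyl carbonate, used together with tert-butyl methyl itaconate.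

Key step: step 7

Assumption: 2-bromo-4,5-dihydroxybenzaldehyde is taken as commercial (otherwise one step from 6-bromoveratraldehyde), and the sense of induction of the cinchona catalyst in step 7 has to be assigned; the route is written for the pseudo-enantiomer that favours 1R.

Step 1
Reactants: 1 2-oxo-2H-pyran-6-carboxylic acid
Product: 2 tert-butyl 2-oxo-2H-pyran-6-carboxylate
Conditions: t-BuOC(=NH)CCl3 (2 equiv), BF3·OEt2 (cat.), CH2Cl2/cyclohexane, rt
Reagents that add atoms: tert-butyl 2,2,2-trichloroacetimidate, CC(C)(C)OC(=N)C(Cl)(Cl)Cl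
Why: Acid-catalysed O-tert-butylation of the carboxylic acid by the imidate should give the ester without any base or nucleophile that could open the pyrone.

Step 2
Reactants: 2 tert-butyl 2-oxo-2H-pyran-6-carboxylate
Product: 4 tert-butyl 3-bromo-2-oxo-2H-pyran-6-carboxylate, via 3,4-dibromo-3,4-dihydropyranone 3 (not isolated)
Conditions: Br2, CH2Cl2, 0 °C to rt; then Et3N, 0 °C
Reagents that add atoms: bromine, BrBr
Why: Bromine addition to the enoate C3=C4 bond and dehydrobromination by the amine (addition–elimination α-bromination of an α,β-unsaturated lactone) should give the 3-bromide, because C5=C6 is deactivated by the ester on C6.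

Step 3
Reactants: 5 2-bromo-4,5-dihydroxybenzaldehyde
Product: 6 2-bromo-4,5-bis(methoxymethoxy)benzaldehyde
Conditions: MOMCl, i-Pr2NEt, CH2Cl2, 0 °C to rt
Reagents that add atoms: chloromethyl methyl ether, COCCl
Why: O-Alkylation of both phenols (Williamson type) gives base-stable acetals that are removed at the end by acid together with the tert-butyl esters.

Step 4
Reactants: 4 tert-butyl 3-bromo-2-oxo-2H-pyran-6-carboxylate, 6 2-bromo-4,5-bis(methoxymethoxy)benzaldehyde
Product: 8 tert-butyl 3-{[2-bromo-4,5-bis(methoxymethoxy)phenyl](hydroxy)methyl}-2-oxo-2H-pyran-6-carboxylate (racemic), via alkenylchromium(III) dichloride 7 (not isolated)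
Conditions: CrCl2 (4 equiv), NiCl2 (2 mol%), DMF, rt; aq. NH4Cl work-up
Reagents that add atoms: none
Why: Nozaki–Hiyama–Kishi coupling, in which nickel should insert into the electron-poor alkenyl C–Br bond of 4 rather than the electron-rich aryl C–Br bond of 6 and the non-basic organochromium adds only to the aldehyde; the carbinol centre forms racemic and is erased in step 7.

Step 5
Reactants: 8 tert-butyl 3-{[2-bromo-4,5-bis(methoxymethoxy)phenyl](hydroxy)methyl}-2-oxo-2H-pyran-6-carboxylate
Product: 9 tert-butyl 3-{[2-bromo-4,5-bis(methoxymethoxy)phenyl][(tert-butoxycarbonyl)oxy]methyl}-2-oxo-2H-pyran-6-carboxylate (racemic)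
Conditions: Boc2O, DMAP (5 mol%), CH2Cl2, 0 °C
Reagents that add atoms: di-tert-butyl dicarbonate, CC(C)(C)OC(=O)OC(=O)OC(C)(C)C
Why: DMAP-catalysed carbonate formation, the standard way to Morita–Baylis–Hillman carbonates, installs a leaving group that later releases tert-butoxide as the internal base.

Step 6
Reactants: 10 4-methyl hydrogen itaconate (4-methoxy-2-methylidene-4-oxobutanoic acid)
Product: 11 1-tert-butyl 4-methyl 2-methylidenebutanedioate
Conditions: t-BuOC(=NH)CCl3 (2 equiv), BF3·OEt2 (cat.), CH2Cl2/cyclohexane, rt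
Reagents that add atoms: tert-butyl 2,2,2-trichloroacetimidate, CC(C)(C)OC(=N)C(Cl)(Cl)Cl
Why: Imidate tert-butylation under acid catalysis esterifies the conjugated acid without base, so the itaconate should not isomerise to the mesaconate, and the two carboxyl groups end up differentiated (methyl on the saturated one, tert-butyl on the conjugated one).

Step 7
Reactants: 9 tert-butyl 3-{[2-bromo-4,5-bis(methoxymethoxy)phenyl][(tert-butoxycarbonyl)oxy]methyl}-2-oxo-2H-pyran-6-carboxylate, 11 1-tert-butyl 4-methyl 2-methylidenebutanedioate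
Product: 13 tert-butyl 3-[(1R,2R)-3-(tert-butoxycarbonyl)-2-(methoxycarbonyl)-6,7-bis(methoxymethoxy)-1,2-dihydronaphthalen-1-yl]-2-oxo-2H-pyran-6-carboxylate, via Heck product 12 (not isolated)
Conditions: Pd2(dba)3 (2.5 mol%), [(t-Bu)3PH]BF4 (6 mol%), Cy2NMe, 1,4-dioxane, 40 °C; then Cs2CO3, (DHQD)2PHAL or (DHQ)2PHAL (20 mol%, the one that furnishes 13), toluene, 0 °C to rt
Reagents that add atoms: none
Why: Proposed new method: the first stage is an ordinary Heck reaction (oxidative addition at the C4a–Br bond, syn-carbopalladation of the methylidene group of 11 at its CH2 terminus, β-hydride elimination to the E-arylidene succinate 12, any double-bond isomer feeding the same dienolate later), and the second stage transfers the chiral-Lewis-base-catalysed asymmetric allylic alkylation of Morita–Baylis–Hillman carbonates (SN2′–SN2′), its closest known reaction type, to a carbonate whose enoate is the pyrone C3′=C4′–C2′=O unit and to an intramolecular ester pronucleophile. A quinuclidine nitrogen of the catalyst should add reversibly to pyrone C4′, tert-butyl carbonate leaves from C1 and falls apart to CO2 and tert-butoxide, this base deprotonates the succinate CH2, and C2 of the dienolate attacks C1 of the catalyst-bound 3-alkylidene lactone, after which loss of the catalyst restores the aromatic pyrone. The ring closes in a 6-exo-trig mode, the accepting C1=C3′ bond lying outside the new ring. C1 is set by the catalyst, which blocks one face of the alkylidene so that C2 enters anti to the ammonium group, and C2, α to the methyl ester and allylic, should equilibrate under the basic conditions to the trans (1R,2R) arrangement. The step needs the coupling to precede ionisation of the carbonate, which is secured by adding the Lewis base only after the Heck stage, and it needs C2 rather than C4 of the ambident dienolate to bond to C1, which the tether secures because attack through C4 would close a four-membered ring.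

Step 8
Reactants: 13 tert-butyl 3-[(1R,2R)-3-(tert-butoxycarbonyl)-2-(methoxycarbonyl)-6,7-bis(methoxymethoxy)-1,2-dihydronaphthalen-1-yl]-2-oxo-2H-pyran-6-carboxylate
Product: 14 (1R,2R)-1-(6-carboxy-2-oxo-2H-pyran-3-yl)-6,7-dihydroxy-2-(methoxycarbonyl)-1,2-dihydronaphthalene-3-carboxylic acid (CNP0239263.1)
Conditions: TFA/CH2Cl2 (1:1), H2O (5 equiv), thioanisole, 0 °C to rt, argon
Reagents that add atoms: none
Why: Acidolysis (E1 loss of isobutene from both tert-butyl esters, hydrolysis of both MOM acetals) should free the two acids and the catechol, while the methyl ester, the lactone and both stereocentres, which see no base after step 7, stay untouched.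

Compound list
1 | 2-oxo-2H-pyran-6-carboxylic acid | OC(=O)c1cccc(=O)o1 | starting material
2 | tert-butyl 2-oxo-2H-pyran-6-carboxylate | CC(C)(C)OC(=O)c1cccc(=O)o1 | intermediate
3 | tert-butyl 3,4-dibromo-2-oxo-3,4-dihydro-2H-pyran-6-carboxylate (trans, racemic; not isolated) | CC(C)(C)OC(=O)C1=CC(Br)C(Br)C(=O)O1 | intermediate
4 | tert-butyl 3-bromo-2-oxo-2H-pyran-6-carboxylate | CC(C)(C)OC(=O)c1ccc(Br)c(=O)o1 | intermediate
5 | 2-bromo-4,5-dihydroxybenzaldehyde | O=Cc1cc(O)c(O)cc1Br | starting material
6 | 2-bromo-4,5-bis(methoxymethoxy)benzaldehyde | O=Cc1cc(OCOC)c(OCOC)cc1Br | intermediate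
7 | [6-(tert-butoxycarbonyl)-2-oxo-2H-pyran-3-yl]chromium(III) dichloride (not isolated) | CC(C)(C)OC(=O)c1ccc([Cr](Cl)Cl)c(=O)o1 | intermediate
8 | tert-butyl 3-{[2-bromo-4,5-bis(methoxymethoxy)phenyl](hydroxy)methyl}-2-oxo-2H-pyran-6-carboxylate (racemic) | CC(C)(C)OC(=O)c1ccc(C(O)c2cc(OCOC)c(OCOC)cc2Br)c(=O)o1 | intermediate
9 | tert-butyl 3-{[2-bromo-4,5-bis(methoxymethoxy)phenyl][(tert-butoxycarbonyl)oxy]methyl}-2-oxo-2H-pyran-6-carboxylate (racemic) | CC(C)(C)OC(=O)OC(c1cc(OCOC)c(OCOC)cc1Br)c1ccc(C(=O)OC(C)(C)C)oc1=O | intermediate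
10 | 4-methyl hydrogen itaconate (4-methoxy-2-methylidene-4-oxobutanoic acid) | C=C(CC(=O)OC)C(=O)O | starting material
11 | 1-tert-butyl 4-methyl 2-methylidenebutanedioate | C=C(CC(=O)OC)C(=O)OC(C)(C)C | intermediate
12 | 1-tert-butyl 4-methyl (2E)-2-{[2-{[(tert-butoxycarbonyl)oxy][6-(tert-butoxycarbonyl)-2-oxo-2H-pyran-3-yl]methyl}-4,5-bis(methoxymethoxy)phenyl]methylidene}butanedioate (racemic at the carbonate carbon; not isolated) | COC(=O)C/C(C(=O)OC(C)(C)C)=C\c1cc(OCOC)c(OCOC)cc1C(OC(=O)OC(C)(C)C)c1ccc(C(=O)OC(C)(C)C)oc1=O | intermediate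
13 | tert-butyl 3-[(1R,2R)-3-(tert-butoxycarbonyl)-2-(methoxycarbonyl)-6,7-bis(methoxymethoxy)-1,2-dihydronaphthalen-1-yl]-2-oxo-2H-pyran-6-carboxylate | COC(=O)[C@H]1C(C(=O)OC(C)(C)C)=Cc2cc(OCOC)c(OCOC)cc2[C@@H]1c1ccc(C(=O)OC(C)(C)C)oc1=O | intermediate
14 | (1R,2R)-1-(6-carboxy-2-oxo-2H-pyran-3-yl)-6,7-dihydroxy-2-(methoxycarbonyl)-1,2-dihydronaphthalene-3-carboxylic acid | COC(=O)[C@H]1C(C(=O)O)=Cc2cc(O)c(O)cc2[C@@H]1c1ccc(C(=O)O)oc1=O | target

Total step count: 8. Longest linear sequence: 6 steps (1 → 2 → 4 → 8 → 9 → 13 → 14; steps 1, 2, 4, 5, 7, 8).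

Steps most likely to fail

Step 7 (Proposed new method). What may go wrong is loss of stereocontrol or chemoselectivity: palladium(0) may ionise the carbonate before or instead of the Lewis base, the amine may add at pyrone C6′ instead of C4′, and long exposure to base may slowly deprotonate C1 and erode the enantiomeric purity. The fallback uses known chemistry and sets out from 9 and 11. The Heck coupling is run alone and 12 is isolated. 12 is then cyclised with Cs2CO3 in DMF, an intramolecular C-alkylation of the ester dienolate by the doubly activated benzylic carbonate. This should give the racemic trans product, that is 13 together with its enantiomer tert-butyl 3-[(1S,2S)-3-(tert-butoxycarbonyl)-2-(methoxycarbonyl)-6,7-bis(methoxymethoxy)-1,2-dihydronaphthalen-1-yl]-2-oxo-2H-pyran-6-carboxylate F1. The two are separated by preparative chromatography on a chiral stationary phase, and the route is rejoined at 13.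

Step 4. What may go wrong is sluggish or unselective formation of the pyranyl–metal species: reduction or homocoupling of 4, or insertion of nickel into the aryl bromide of 6. The fallback sets out from 4 and 6 and builds the carbinol through the ketone. 4 is stannylated with hexamethylditin and Pd(PPh3)4 to tert-butyl 2-oxo-3-(trimethylstannyl)-2H-pyran-6-carboxylate F2. Aldehyde 6 is oxidised (Pinnick) to 2-bromo-4,5-bis(methoxymethoxy)benzoic acid F3 and converted with 1-chloro-N,N,2-trimethylprop-1-en-1-amine under neutral conditions into 2-bromo-4,5-bis(methoxymethoxy)benzoyl chloride F4. Stille acylation of F2 with F4 gives tert-butyl 3-[2-bromo-4,5-bis(methoxymethoxy)benzoyl]-2-oxo-2H-pyran-6-carboxylate F5, and Luche reduction (NaBH4, CeCl3, MeOH, low temperature) gives 8, where the route is rejoined.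

Step 8. What may go wrong is alkylation of the liberated, electron-rich catechol ring by tert-butyl and methoxymethyl cations or by formaldehyde in strong acid, and air oxidation of the dihydronaphthalene during work-up. The fallback sets out from 13 and unmasks in two stages without free methoxymethyl cations. ZnBr2 and propane-1-thiol in CH2Cl2 cleave the MOM ethers by transfer to sulfur and give tert-butyl 3-[(1R,2R)-3-(tert-butoxycarbonyl)-6,7-dihydroxy-2-(methoxycarbonyl)-1,2-dihydronaphthalen-1-yl]-2-oxo-2H-pyran-6-carboxylate F6. A short treatment with TFA/CH2Cl2 and a cation scavenger then removes the tert-butyl esters and gives 14.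

Further compounds
F1 | step 7 | tert-butyl 3-[(1S,2S)-3-(tert-butoxycarbonyl)-2-(methoxycarbonyl)-6,7-bis(methoxymethoxy)-1,2-dihydronaphthalen-1-yl]-2-oxo-2H-pyran-6-carboxylate | COC(=O)[C@@H]1C(C(=O)OC(C)(C)C)=Cc2cc(OCOC)c(OCOC)cc2[C@H]1c1ccc(C(=O)OC(C)(C)C)oc1=O
F2 | step 4 | tert-butyl 2-oxo-3-(trimethylstannyl)-2H-pyran-6-carboxylate | CC(C)(C)OC(=O)c1ccc([Sn](C)(C)C)c(=O)o1
F3 | step 4 | 2-bromo-4,5-bis(methoxymethoxy)benzoic acid | OC(=O)c1cc(OCOC)c(OCOC)cc1Br
F4 | step 4 | 2-bromo-4,5-bis(methoxymethoxy)benzoyl chloride | ClC(=O)c1cc(OCOC)c(OCOC)cc1Br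
F5 | step 4 | tert-butyl 3-[2-bromo-4,5-bis(methoxymethoxy)benzoyl]-2-oxo-2H-pyran-6-carboxylate | CC(C)(C)OC(=O)c1ccc(C(=O)c2cc(OCOC)c(OCOC)cc2Br)c(=O)o1
F6 | step 8 | tert-butyl 3-[(1R,2R)-3-(tert-butoxycarbonyl)-6,7-dihydroxy-2-(methoxycarbonyl)-1,2-dihydronaphthalen-1-yl]-2-oxo-2H-pyran-6-carboxylate | COC(=O)[C@H]1C(C(=O)OC(C)(C)C)=Cc2cc(O)c(O)cc2[C@@H]1c1ccc(C(=O)OC(C)(C)C)oc1=O
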